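(The numbers in the tables stem from a simulated flask from invented constants, noise included.)

- At early times the alpha run showed a short lag: target stood at 2.7% after 1.33 min and 8.5% after 3.00 min, so it rose faster in the second stretch than in the first. That is the first thing I would watch.

| flask | substrate | coupling partner | free catalyst | remark |
|---|---|---|---|---|
| zeta | 0.074 M | 0.099 M | 1.4 mM | run made earlier |
| alpha | 0.17 M | 0.099 M | 1.4 mM | run made earlier |
| epsilon | 0.11 M | 0.099 M | 2.1 mM | run made earlier |
| flask | 0.11 M | 0.0990 M | 1.4 mM |  |

| zeta: time / min | zeta: target / % | alpha: time / min | alpha: target / % | epsilon: time / min | epsilon: target / % |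
|---|---|---|---|---|---|
| 5.00 | 19.4 | 1.33 | 2.7 | 5.00 | 28.5 |
| 10.0 | 34.8 | 3.00 | 8.5 | 10.0 | 45.9 |
| 15.0 | 42.3 | 8.00 | 24.9 | 15.0 | 52.9 |
| 20.0 | 46.1 | 20.0 | 37.0 | 20.0 | 56.2 |

(scatter of a reading: 1 percentage point)

- the numbers in the tables scatter by 1 percentage point (one standard deviation)
- what has left substrate counts as converted, also if it is not yet product
- no earlier run changes the charge of coupling partner; that part of a forecast is a guess

- apparent order in coupling partner when 50% of the substrate are converted (percent change of the rate of making target for one percent more coupling partner charged)
- factor on the rate of making target when 50% of the substrate are converted if free catalyst is charged twice over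

- The next rung was slower. In the zeta and epsilon runs, the target gained per stretch shrank steadily, and I named the late time for that gain to fall by a factor of 2 the fade half-life.
- The last two stretches gave 5.10 min for zeta and 4.61 min for epsilon, so I carried 4.85 min as a rough reading, given the scatter of 1 percentage point.
- The zeta run flattened with coupling partner to spare: substrate was its limiting reagent, and the target made was less than the partner charged. I therefore suspected the catalyst.
- My rough rule held the substrate and coupling partner charges fixed and compared two flasks at the same conversion. It took a doubled catalyst charge to start 2 times as fast, to arrive in about the arrival time divided by 2, and so to have aged less by then. The factor on the rate at that conversion is then 2 times 2 raised to arrival time over twice the fade half-life.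
- I guessed arrival at about two fade half-lives, when the rate has fallen 4-fold, which gave me a factor of 4. No earlier run varied coupling partner, so I committed to no order there.
- The forecast gave 0.7 for the order and 2.2 for the factor, lower than mine, noting that "catalyst death could also fit".

- The flask gave an order of 0.85 in coupling partner and a factor of 3.56 for doubled catalyst.

    free catalyst + open intermediate ⇌ catalyst intermediate (K = 22.0 L mol⁻¹, k = 8.60 L mol⁻¹ s⁻¹)
    free catalyst → spent catalyst (k = 0.00180 s⁻¹)
    coupling partner + catalyst intermediate → free catalyst + target (k = 4.90 L mol⁻¹ s⁻¹)
    substrate + free catalyst ⇌ free catalyst + open intermediate (K = 0.740, k = 2.20 L mol⁻¹ s⁻¹)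

- By 7.50 min, spent catalyst already stood at 49.4% of the catalyst charged. This flask passed 50% conversion at 10.4 min, which is 2.14 fade half-lives. With that arrival, my rule gave 4.21 for the flask charged with twice the catalyst, against the 3.56 it actually showed.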